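**Retrosynthetic overview**
1. Target 20 ⇐ threefold olefin cross-metathesis (allyl → prenyl) of triallyl tetraphenol 18; the prenyl groups come last because alkenes would not survive the oxidative rearrangement.
2. 18 ⇐ three aromatic Claisen rearrangements of the 5,7,2'-tri-O-allyl ether 16 (4'-O blocked as MOM), so allyl can only end up at C6, C8 and C3'.
3. Isoflavone core 12 ⇐ Tl(III) 1,2-aryl shift of chalcone 9, then acid closure of the pyranone ring (the only ring built; rings A and B are bought).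
4. Chalcone 9 ⇐ key C–C bond: intermolecular Claisen–Schmidt aldol condensation of acetophenone 3 (from phloroacetophenone) with aldehyde 7 (from 2,4-dihydroxybenzaldehyde).

Assumption: the target has no stereocentre and is achiral, so there is no enantiomer to select; the stereocentres of 8 and 11 are racemic and are erased in the next operation.

**Route**

Step 1
Reactants: 1 2,4,6-trihydroxyacetophenone; 2 benzyl bromide
Product: 3 1-[2,4-bis(benzyloxy)-6-hydroxyphenyl]ethan-1-one
Conditions: BnBr (2.1 equiv), K2CO3 (2.2 equiv), DMF, rt, 16 h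
Reagents that add atoms: benzyl bromide, BrCc1ccccc1
Why: Williamson etherification stops at the bis-ether because the last ortho OH is hydrogen-bonded to the acetyl carbonyl and is the least nucleophilic.

Step 2
Reactants: 4 2,4-dihydroxybenzaldehyde; 5 chloromethyl methyl ether
Product: 6 2-hydroxy-4-(methoxymethoxy)benzaldehyde
Conditions: MOMCl (1.1 equiv), K2CO3 (1.5 equiv), acetone, 0 °C to rt
Reagents that add atoms: chloromethyl methyl ether, COCCl
Why: Regioselective O-alkylation, since the 4-OH is more acidic and not chelated to the aldehyde, unlike the 2-OH.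

Step 3
Reactants: 6 2-hydroxy-4-(methoxymethoxy)benzaldehyde; 2 benzyl bromide
Product: 7 2-(benzyloxy)-4-(methoxymethoxy)benzaldehyde
Conditions: BnBr (1.2 equiv), K2CO3 (2 equiv), DMF, 60 °C
Reagents that add atoms: benzyl bromide, BrCc1ccccc1
Why: Williamson etherification under slightly forcing conditions alkylates the chelated 2-OH and gives an acid-stable ether on the future 2'-oxygen.

Step 4
Reactants: 3 1-[2,4-bis(benzyloxy)-6-hydroxyphenyl]ethan-1-one; 7 2-(benzyloxy)-4-(methoxymethoxy)benzaldehyde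
Product: 9 (E)-1-[2,4-bis(benzyloxy)-6-hydroxyphenyl]-3-[2-(benzyloxy)-4-(methoxymethoxy)phenyl]prop-2-en-1-one, via β-hydroxy ketone 8 (not isolated)
Conditions: KOH (50% aq, 10 equiv), EtOH, rt, 36–48 h; then cold 1 M HCl to pH 5
Reagents that add atoms: none
Why: Claisen–Schmidt crossed aldol condensation of a methyl ketone enolate with a non-enolisable aldehyde, where E1cB dehydration of the racemic aldol gives the thermodynamically favoured E-enone.

Step 5
Reactants: 9 (E)-chalcone from step 4; 10 methanol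
Product: 11 1-[2,4-bis(benzyloxy)-6-hydroxyphenyl]-2-[2-(benzyloxy)-4-(methoxymethoxy)phenyl]-3,3-dimethoxypropan-1-one (racemic)
Conditions: Tl(NO3)3·3H2O (1.2 equiv), MeOH/HC(OMe)3 1:1, rt, 3 h; aq NaHCO3 work-up, crude used directly
Reagents that add atoms: methanol, CO
Why: Thallium(III)-mediated oxidative rearrangement of a chalcone, in which the electron-rich 2,4-dialkoxyphenyl ring undergoes the 1,2-aryl shift and methanol traps the cation as the dimethyl acetal (the new stereocentre is racemic and is lost in step 6).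

Step 6
Reactants: 11 dimethyl acetal from step 5
Product: 12 5,7-bis(benzyloxy)-3-[2-(benzyloxy)-4-hydroxyphenyl]-4H-chromen-4-one
Conditions: 10% aq HCl, MeOH/THF, reflux, 2–3 h
Reagents that add atoms: none
Why: Acid-catalysed acetal cyclisation–elimination by the free A-ring phenol forms the pyranone ring and cleaves the MOM ether, while the benzyl ether on the B-ring 2-oxygen rules out the competing benzofuran closure.

Step 7
Reactants: 12 5,7-bis(benzyloxy)-3-[2-(benzyloxy)-4-hydroxyphenyl]-4H-chromen-4-one; 5 chloromethyl methyl ether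
Product: 13 5,7-bis(benzyloxy)-3-[2-(benzyloxy)-4-(methoxymethoxy)phenyl]-4H-chromen-4-one
Conditions: MOMCl (1.5 equiv), K2CO3 (3 equiv), acetone, rt to 50 °C
Reagents that add atoms: chloromethyl methyl ether, COCCl
Why: O-Alkylation of the only free phenol re-masks the 4'-oxygen with a group that survives hydrogenolysis, base and heat and later comes off under conditions harmless to allyl groups.

Step 8
Reactants: 13 5,7-bis(benzyloxy)-3-[2-(benzyloxy)-4-(methoxymethoxy)phenyl]-4H-chromen-4-one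
Product: 14 5,7-dihydroxy-3-[2-hydroxy-4-(methoxymethoxy)phenyl]-4H-chromen-4-one
Conditions: H2 (1 atm), 10% Pd/C, EtOAc/THF 1:1, rt, stopped after 3 equiv H2
Reagents that add atoms: none
Why: Catalytic hydrogenolysis cleaves the three benzyl ethers under neutral conditions that leave the MOM ether and the chromone double bond intact.

Step 9
Reactants: 14 5,7-dihydroxy-3-[2-hydroxy-4-(methoxymethoxy)phenyl]-4H-chromen-4-one; 15 allyl bromide
Product: 16 5,7-bis(allyloxy)-3-[2-(allyloxy)-4-(methoxymethoxy)phenyl]-4H-chromen-4-one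
Conditions: allyl bromide (6 equiv), K2CO3 (6 equiv), DMF, 60 °C, 16 h
Reagents that add atoms: allyl bromide, C=CCBr
Why: Exhaustive Williamson O-allylation, with excess reagent in warm DMF also alkylating the chelated 5-OH.

Step 10
Reactants: 16 5,7-bis(allyloxy)-3-[2-(allyloxy)-4-(methoxymethoxy)phenyl]-4H-chromen-4-one
Product: 17 6,8-diallyl-3-[3-allyl-2-hydroxy-4-(methoxymethoxy)phenyl]-5,7-dihydroxy-4H-chromen-4-one
Conditions: N,N-diethylaniline (degassed), 200 °C, sealed tube, Ar, 4–6 h
Reagents that add atoms: none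
Why: Three aromatic Claisen [3,3] rearrangements that are regioconvergent, because the 2'-O-allyl has only C3' as a free ortho position and the 5-O/7-O pair can only fill C6 and C8 (a 5-O-allyl that finds C6 occupied relays to C8 by the para-Claisen/Cope path).

Step 11
Reactants: 17 6,8-diallyl-3-[3-allyl-2-hydroxy-4-(methoxymethoxy)phenyl]-5,7-dihydroxy-4H-chromen-4-one
Product: 18 6,8-diallyl-3-(3-allyl-2,4-dihydroxyphenyl)-5,7-dihydroxy-4H-chromen-4-one
Conditions: 3 M aq HCl/MeOH 1:5, 50 °C, 3 h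
Reagents that add atoms: none
Why: Acid hydrolysis of the MOM acetal is done at the allyl stage because terminal alkenes are not protonated under these conditions, whereas prenyl groups next to phenols would cyclise to chromans.

Step 12
Reactants: 18 6,8-diallyl-3-(3-allyl-2,4-dihydroxyphenyl)-5,7-dihydroxy-4H-chromen-4-one; 19 2-methylbut-2-ene
Product: 20 euchrenone b2, 3-[2,4-dihydroxy-3-(3-methylbut-2-en-1-yl)phenyl]-5,7-dihydroxy-6,8-bis(3-methylbut-2-en-1-yl)-4H-chromen-4-one
Conditions: Grubbs II (10 mol%), 2-methylbut-2-ene/CH2Cl2 1:2, 40 °C, sealed tube, 16 h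
Reagents that add atoms: 2-methylbut-2-ene, CC=C(C)C
Why: Olefin cross-metathesis of each terminal allyl group with a large excess of the trisubstituted alkene gives the prenyl group selectively, and the free phenols are tolerated by the ruthenium carbene.

**Compound list**
1 | 2,4,6-trihydroxyacetophenone | CC(=O)c1c(O)cc(O)cc1O | starting material
2 | benzyl bromide | BrCc1ccccc1 | starting material
3 | 1-[2,4-bis(benzyloxy)-6-hydroxyphenyl]ethan-1-one | CC(=O)c1c(O)cc(OCc2ccccc2)cc1OCc1ccccc1 | intermediate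
4 | 2,4-dihydroxybenzaldehyde | O=Cc1ccc(O)cc1O | starting material
5 | chloromethyl methyl ether | COCCl | starting material
6 | 2-hydroxy-4-(methoxymethoxy)benzaldehyde | O=Cc1ccc(OCOC)cc1O | intermediate
7 | 2-(benzyloxy)-4-(methoxymethoxy)benzaldehyde | O=Cc1ccc(OCOC)cc1OCc1ccccc1 | intermediate
8 | 1-[2,4-bis(benzyloxy)-6-hydroxyphenyl]-3-[2-(benzyloxy)-4-(methoxymethoxy)phenyl]-3-hydroxypropan-1-one (racemic, not isolated) | O=C(CC(O)c1ccc(OCOC)cc1OCc1ccccc1)c1c(O)cc(OCc2ccccc2)cc1OCc1ccccc1 | intermediate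
9 | (E)-1-[2,4-bis(benzyloxy)-6-hydroxyphenyl]-3-[2-(benzyloxy)-4-(methoxymethoxy)phenyl]prop-2-en-1-one | O=C(/C=C/c1ccc(OCOC)cc1OCc1ccccc1)c1c(O)cc(OCc2ccccc2)cc1OCc1ccccc1 | intermediate
10 | methanol | CO | starting material
11 | 1-[2,4-bis(benzyloxy)-6-hydroxyphenyl]-2-[2-(benzyloxy)-4-(methoxymethoxy)phenyl]-3,3-dimethoxypropan-1-one (racemic) | COC(OC)C(c1ccc(OCOC)cc1OCc1ccccc1)C(=O)c1c(O)cc(OCc2ccccc2)cc1OCc1ccccc1 | intermediate
12 | 5,7-bis(benzyloxy)-3-[2-(benzyloxy)-4-hydroxyphenyl]-4H-chromen-4-one | O=c1c(-c2ccc(O)cc2OCc2ccccc2)coc2cc(OCc3ccccc3)cc(OCc3ccccc3)c12 | intermediate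
13 | 5,7-bis(benzyloxy)-3-[2-(benzyloxy)-4-(methoxymethoxy)phenyl]-4H-chromen-4-one | O=c1c(-c2ccc(OCOC)cc2OCc2ccccc2)coc2cc(OCc3ccccc3)cc(OCc3ccccc3)c12 | intermediate
14 | 5,7-dihydroxy-3-[2-hydroxy-4-(methoxymethoxy)phenyl]-4H-chromen-4-one | O=c1c(-c2ccc(OCOC)cc2O)coc2cc(O)cc(O)c12 | intermediate
15 | allyl bromide | C=CCBr | starting material
16 | 5,7-bis(allyloxy)-3-[2-(allyloxy)-4-(methoxymethoxy)phenyl]-4H-chromen-4-one | O=c1c(-c2ccc(OCOC)cc2OCC=C)coc2cc(OCC=C)cc(OCC=C)c12 | intermediate
17 | 6,8-diallyl-3-[3-allyl-2-hydroxy-4-(methoxymethoxy)phenyl]-5,7-dihydroxy-4H-chromen-4-one | O=c1c(-c2ccc(OCOC)c(CC=C)c2O)coc2c(CC=C)c(O)c(CC=C)c(O)c12 | intermediate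
18 | 6,8-diallyl-3-(3-allyl-2,4-dihydroxyphenyl)-5,7-dihydroxy-4H-chromen-4-one | O=c1c(-c2ccc(O)c(CC=C)c2O)coc2c(CC=C)c(O)c(CC=C)c(O)c12 | intermediate
19 | 2-methylbut-2-ene | CC=C(C)C | starting material
20 | euchrenone b2 | CC(C)=CCc1c(O)ccc(-c2coc3c(CC=C(C)C)c(O)c(CC=C(C)C)c(O)c3c2=O)c1O | target

**Totals**
Total step count: 12. Longest linear sequence: 11 steps (4 → 20, steps 2–12).

**Three steps most likely to fail**

Step 5 (Tl(III) aryl shift; risks are aurone formation from the free 2'-OH chalcone and oxidation of the electron-rich rings). Fallback: from 9, NaOAc in refluxing EtOH closes the chalcone by intramolecular oxa-Michael addition to the racemic flavanone 5,7-bis(benzyloxy)-2-[2-(benzyloxy)-4-(methoxymethoxy)phenyl]chroman-4-one F1. This is then subjected to the hypervalent-iodine 2,3-aryl migration (PhI(OAc)2, cat. H2SO4, HC(OMe)3, rt), which gives the isoflavone directly without thallium. Warming the crude product in HCl/MeOH completes MOM cleavage and rejoins the route at 12.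

Step 10 (triple Claisen; risks are incomplete or messy rearrangement of the 5-O-allyl group and thermal decomposition). Fallback: from 14, allyl bromide (2.2 equiv) and K2CO3 in refluxing acetone alkylate only the 7- and 2'-OH, leaving the chelated 5-OH free, to give 7-(allyloxy)-3-[2-(allyloxy)-4-(methoxymethoxy)phenyl]-5-hydroxy-4H-chromen-4-one F2. Claisen rearrangement (PhNEt2, 190 °C) gives 8-allyl-3-[3-allyl-2-hydroxy-4-(methoxymethoxy)phenyl]-5,7-dihydroxy-4H-chromen-4-one F3; any 6-allyl isomer need not be separated because it ends at the same compound. The acidic 7-OH alone is then re-allylated (allyl bromide 1.1 equiv, KHCO3, DMF, rt) to 8-allyl-7-(allyloxy)-3-[3-allyl-2-hydroxy-4-(methoxymethoxy)phenyl]-5-hydroxy-4H-chromen-4-one F4. A second Claisen rearrangement into the last free A-ring position returns to 17.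

Step 12 (threefold cross-metathesis on a free tetraphenol; risks are catalyst inhibition by the chelating phenols, partial conversion and allyl-to-propenyl isomerisation). Fallback: from 18, Ac2O, pyridine and DMAP give the tetraacetate 6,8-diallyl-3-(2,4-diacetoxy-3-allylphenyl)-4-oxo-4H-chromene-5,7-diyl diacetate F5. Cross-metathesis with 19 (Grubbs II, CH2Cl2, 40 °C) gives 3-[2,4-diacetoxy-3-(3-methylbut-2-en-1-yl)phenyl]-6,8-bis(3-methylbut-2-en-1-yl)-4-oxo-4H-chromene-5,7-diyl diacetate F6. Mild methanolysis (K2CO3, MeOH, rt) removes the acetates without acid and returns to 20.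

**Further compounds**
F1 | step 5 | 5,7-bis(benzyloxy)-2-[2-(benzyloxy)-4-(methoxymethoxy)phenyl]chroman-4-one (racemic) | O=C1CC(c2ccc(OCOC)cc2OCc2ccccc2)Oc2cc(OCc3ccccc3)cc(OCc3ccccc3)c21
F2 | step 10 | 7-(allyloxy)-3-[2-(allyloxy)-4-(methoxymethoxy)phenyl]-5-hydroxy-4H-chromen-4-one | O=c1c(-c2ccc(OCOC)cc2OCC=C)coc2cc(OCC=C)cc(O)c12
F3 | step 10 | 8-allyl-3-[3-allyl-2-hydroxy-4-(methoxymethoxy)phenyl]-5,7-dihydroxy-4H-chromen-4-one | O=c1c(-c2ccc(OCOC)c(CC=C)c2O)coc2c(CC=C)c(O)cc(O)c12
F4 | step 10 | 8-allyl-7-(allyloxy)-3-[3-allyl-2-hydroxy-4-(methoxymethoxy)phenyl]-5-hydroxy-4H-chromen-4-one | O=c1c(-c2ccc(OCOC)c(CC=C)c2O)coc2c(CC=C)c(OCC=C)cc(O)c12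
F5 | step 12 | 6,8-diallyl-3-(2,4-diacetoxy-3-allylphenyl)-4-oxo-4H-chromene-5,7-diyl diacetate | CC(=O)Oc1ccc(-c2coc3c(CC=C)c(OC(C)=O)c(CC=C)c(OC(C)=O)c3c2=O)c(OC(C)=O)c1CC=C
F6 | step 12 | 3-[2,4-diacetoxy-3-(3-methylbut-2-en-1-yl)phenyl]-6,8-bis(3-methylbut-2-en-1-yl)-4-oxo-4H-chromene-5,7-diyl diacetate | CC(=O)Oc1ccc(-c2coc3c(CC=C(C)C)c(OC(C)=O)c(CC=C(C)C)c(OC(C)=O)c3c2=O)c(OC(C)=O)c1CC=C(C)C
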